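## Retrosynthetic overview (disconnections listed in the order the bonds are made)
1. Cα=Cβ of the enone: Claisen–Schmidt union of acetophenone 1 and benzaldehyde 2 (through aldol 3) gives chalcone 4. Its non-chelated 4'-OH is masked as acetate 5.
2. C1–C2 and C5–C6 of the cyclohexene: endo [4+2] of 5 and (E)-β-ocimene 6 on a stoichiometric chiral (S)-VANOL borate (chelates 7 and 8) gives 9. This one step sets C1, C2 and C6.
3. Acetate removal converts 9 into the target 10.
4. Ring order: ring A (trioxygenated arene) and ring B (phenyl) are bought. The cyclohexene is the only ring formed (step 3).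

Assumption: (E)-β-ocimene is bought (any Z isomer cannot reach the s-cis diene and stays inert), and the facial sense of the (S)-VANOL borate is assigned from a quadrant model of the tetrahedral chelate, not from a known result, so it must be confirmed on the first run by chiral HPLC and sign of rotation (both ligand antipodes are sold).

(S)-VANOL = (S)-3,3'-diphenyl-2,2'-binaphthalene-1,1'-diol.

## Route

Step 1
Reactants: 1 2',4'-dihydroxy-6'-methoxyacetophenone; 2 benzaldehyde
Product: 4 cardamonin [(2E)-1-(2,4-dihydroxy-6-methoxyphenyl)-3-phenylprop-2-en-1-one], via aldol adduct 3 (not isolated)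
Conditions: KOH (50% aq., 15 equiv), 2 (1.3 equiv), EtOH, 0 °C to rt, 48 h; then cold 1 N HCl to pH 4
Reagents that add atoms: none
Why: Claisen–Schmidt (crossed aldol) condensation, in which the methyl ketone enolate adds to non-enolisable benzaldehyde and aldol 3 loses water by E1cB to the conjugated, thermodynamically favoured (E)-enone, so no stereocentre remains.

Step 2
Reactants: 4 cardamonin
Product: 5 4'-O-acetylcardamonin [3-hydroxy-5-methoxy-4-[(2E)-3-phenylprop-2-enoyl]phenyl acetate]
Conditions: Ac2O (1.05 equiv), pyridine, 0 °C, 2 h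
Reagents that add atoms: acetic anhydride, CC(=O)OC(C)=O
Why: Chemoselective O-acylation, because the 2'-OH is locked in a strong hydrogen bond to the ketone and is flanked by the acyl group, so one equivalent of Ac2O takes only the free, more acidic 4'-OH; no stereocentre is formed.

Step 3
Reactants: 5 4'-O-acetylcardamonin; 6 (E)-β-ocimene [(3E)-3,7-dimethylocta-1,3,6-triene]
Product: 9 4'-O-acetylisopanduratin A (endo adduct; 1R,2S,6R; aroyl cis to prenyl; aroyl trans to phenyl), via borate chelate 7 (not isolated), via adduct borate 8 (not isolated)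
Conditions: (S)-VANOL (1.2 equiv), B(OPh)3 (1.1 equiv), THF, rt, 1 h; add 5, rt, 1 h; evaporate THF and PhOH (0.1 mbar, 50 °C); 6 (5 equiv), 5 Å MS, PhCF3, 40 °C, 48 h; H2O–THF, rt, 1 h; SiO2 (exo isomer removed, VANOL recovered)
Reagents that add atoms: none
Why: Lewis-acid-templated asymmetric Diels–Alder reaction, in which binding the 2'-oxygen and the ketone oxygen of 5 to the tetracoordinate (S)-VANOL borate lowers the enone LUMO and leaves only its Cα-Re/Cβ-Re face open, the CH2 terminus of the s-cis (E)-diene bonds to Cβ (ortho rule), suprafacial addition keeps aroyl and phenyl trans (C1 R, C6 R), and the endo transition state (aroyl under the diene) places the outward-pointing prenyl group cis to the aroyl group (C2 S).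

Step 4
Reactants: 9 4'-O-acetylisopanduratin A
Product: 10 isopanduratin A [(2,4-dihydroxy-6-methoxyphenyl)[(1R,2S,6R)-3-methyl-2-(3-methylbut-2-en-1-yl)-6-phenylcyclohex-3-en-1-yl]methanone]
Conditions: K2CO3 (1.5 equiv), MeOH, 0 °C, 30 min; then 1 N HCl to pH 5
Reagents that add atoms: none
Why: Base-mediated transesterification (methanolysis) of the activated aryl acetate is far faster than enolisation of the hindered, phenoxide-deactivated ketone, so C1 (equatorial aroyl next to equatorial phenyl, already the favoured arrangement), C2 and C6 are untouched.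

## Compound list
SMILES cannot carry the biaryl axis of the VANOL unit. It is (S) wherever the name says so.

1 | 1-(2,4-dihydroxy-6-methoxyphenyl)ethan-1-one | CC(=O)c1c(O)cc(O)cc1OC | starting material
2 | benzaldehyde | O=Cc1ccccc1 | starting material
3 | 1-(2,4-dihydroxy-6-methoxyphenyl)-3-hydroxy-3-phenylpropan-1-one (racemic aldol adduct) | COc1cc(O)cc(O)c1C(=O)CC(O)c1ccccc1 | intermediate
4 | cardamonin, (2E)-1-(2,4-dihydroxy-6-methoxyphenyl)-3-phenylprop-2-en-1-one | COc1cc(O)cc(O)c1C(=O)/C=C/c1ccccc1 | intermediate
5 | 4'-O-acetylcardamonin, 3-hydroxy-5-methoxy-4-[(2E)-3-phenylprop-2-enoyl]phenyl acetate | COc1cc(OC(C)=O)cc(O)c1C(=O)/C=C/c1ccccc1 | intermediate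
6 | (E)-β-ocimene, (3E)-3,7-dimethylocta-1,3,6-triene | C=C/C(C)=C/CC=C(C)C | starting material
7 | spiro borate chelate: tetracoordinate boron bound to the 2'-O and the ketone O of 5 and to both O atoms of (S)-VANOL, (E)-enone intact | COc1cc(OC(C)=O)cc2c1C(/C=C/c1ccccc1)=[O+][B-]1(O2)Oc2c3ccccc3cc(-c3ccccc3)c2-c2c(O1)c1ccccc1cc2-c1ccccc1 | intermediate
8 | the same (S)-VANOL spiro borate carrying the (1R,2S,6R) cycloadduct | COc1cc(OC(C)=O)cc2c1C([C@@H]1[C@H](CC=C(C)C)C(C)=CC[C@H]1c1ccccc1)=[O+][B-]1(O2)Oc2c3ccccc3cc(-c3ccccc3)c2-c2c(O1)c1ccccc1cc2-c1ccccc1 | intermediate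
9 | 4'-O-acetylisopanduratin A, 3-hydroxy-5-methoxy-4-{[(1R,2S,6R)-3-methyl-2-(3-methylbut-2-en-1-yl)-6-phenylcyclohex-3-en-1-yl]carbonyl}phenyl acetate | COc1cc(OC(C)=O)cc(O)c1C(=O)[C@@H]1[C@H](CC=C(C)C)C(C)=CC[C@H]1c1ccccc1 | intermediate
10 | isopanduratin A, (1R,2S,6R) | COc1cc(O)cc(O)c1C(=O)[C@@H]1[C@H](CC=C(C)C)C(C)=CC[C@H]1c1ccccc1 | target

## Count and risks
Total steps: 4. Longest linear sequence: 4 (1 → 4 → 5 → 9 → 10).

**Step 3.** Facial, endo/exo and regiochemical control all rest on one templated cycloaddition, and the diene is only moderately reactive. The fallback gives up asymmetric induction and resolves instead. It sets out from 5 (with 6). The two are heated without any boron reagent (toluene, BHT, sealed tube, 150 °C). The endo adduct is freed from the exo isomer on SiO2 as the racemate, a 1:1 mixture of 9 and its mirror image, ent-4'-O-acetylisopanduratin A F1. The racemate is split by preparative SFC on an amylose tris(3,5-dimethylphenylcarbamate) phase. The (1R,2S,6R) fraction is 9, where the fallback rejoins the route.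

**Step 1.** The doubly deprotonated acetophenone enolises poorly, so conversion can stall, and acidification can close 4 to the flavanone. The fallback lowers the charge by protecting first. It sets out from 1. MOMCl (1.1 equiv), iPr2NEt, CH2Cl2, 0 °C alkylates only the non-chelated 4-OH and gives 1-[2-hydroxy-6-methoxy-4-(methoxymethoxy)phenyl]ethan-1-one F2. KOH/EtOH and 2 then give the 4'-O-MOM chalcone F3. HCl in MeOH at rt removes the acetal and delivers 4, where the fallback rejoins the route.

**Step 2.** Over-acetylation to the diacetate or acetyl scrambling is possible. The fallback drops the protecting group. It sets out from 4, which is loaded directly on the (S)-VANOL phenyl borate. The borate is used at 2.2 equiv so that the free 4'-OH cannot starve the chelate of boron. This gives the free-phenol borate chelate F4, which reacts with 6 as in step 3 to give the free-phenol adduct borate F5. H2O–THF hydrolysis frees the target, so the fallback rejoins at 10 and steps 2 and 4 fall away. It is kept as the fallback because a free phenol can scramble the borate and erode ee.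

## Further compounds
F1 | step 3 | ent-4'-O-acetylisopanduratin A, (1S,2R,6S) | COc1cc(OC(C)=O)cc(O)c1C(=O)[C@H]1[C@@H](CC=C(C)C)C(C)=CC[C@@H]1c1ccccc1
F2 | step 1 | 1-[2-hydroxy-6-methoxy-4-(methoxymethoxy)phenyl]ethan-1-one | CC(=O)c1c(O)cc(OCOC)cc1OC
F3 | step 1 | (2E)-1-[2-hydroxy-6-methoxy-4-(methoxymethoxy)phenyl]-3-phenylprop-2-en-1-one | COCOc1cc(O)c(C(=O)/C=C/c2ccccc2)c(OC)c1
F4 | step 2 | (S)-VANOL spiro borate chelate of cardamonin, 4'-OH free | COc1cc(O)cc2c1C(/C=C/c1ccccc1)=[O+][B-]1(O2)Oc2c3ccccc3cc(-c3ccccc3)c2-c2c(O1)c1ccccc1cc2-c1ccccc1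
F5 | step 2 | (S)-VANOL spiro borate of isopanduratin A, (1R,2S,6R), 4'-OH free | COc1cc(O)cc2c1C([C@@H]1[C@H](CC=C(C)C)C(C)=CC[C@H]1c1ccccc1)=[O+][B-]1(O2)Oc2c3ccccc3cc(-c3ccccc3)c2-c2c(O1)c1ccccc1cc2-c1ccccc1
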